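**Plan**
- Cuts, in retrosynthetic order (ring D numbered C1(=O), C2–OMe, C3–H, C4(=O), C5–OAr, C6–alkyl): C1–C2 (ring expansion of a cyclobutenone), C3–C4 (vinyl anion onto a cyclobutenedione), O–C5 (ring-C phenoxide onto a chlorocyclobutenedione, which closes the 18-membered ring), C6–CH2 (Grignard onto dimethyl squarate), then the A–O–B ether (Ullmann) and the B–C ethylene bridge (Wittig, diimide).
- Enabling feature: C5 and C6, the only ring-D atoms shared with the 18-membered ring, are adjacent and, together with C1 and C4, are the four carbons of a squarate; C2(OMe)–C3(H) is a (Z)-2-methoxyvinyl unit. The macrocycle is therefore closed on the four-membered ring and keeps its size when that ring expands.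
- Forward order: ring-C phosphonium salt + ring-B aldehyde → bibenzyl; ring A by Ullmann coupling; bromide → Grignard → squarate; acid unmasking; macrocyclisation; vinyl carbinol; ring D by thermolysis; debenzylation and oxidation.
- Stereochemistry: the target has no stereocentre. The (Z)-enol ether (from the (Z)-bromide, with retention) and the racemic carbinol disappear when ring D aromatises.

Key step: step 15

Remark: the target SMILES carries no stereodescriptor and the 18-membered ring is taken as conformationally mobile, so the compound is treated as achiral and no asymmetric step is needed.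

**Route**

Step 1
Reactants: 1 3-hydroxybenzaldehyde
Product: 2 3-(methoxymethoxy)benzaldehyde
Conditions: MOMCl, i-Pr2NEt, CH2Cl2, 0 °C to rt
Reagents that add atoms: chloromethyl methyl ether, COCCl
Why: O-alkylation of the phenol (MOM acetal protection) gives an ether that tolerates ylide, diimide, copper/carbonate, Appel and Grignard conditions and is later cleaved by the same aqueous acid that hydrolyses the squarate ester.

Step 2
Reactants: 2 3-(methoxymethoxy)benzaldehyde
Product: 3 [3-(methoxymethoxy)phenyl]methanol
Conditions: NaBH4, MeOH, 0 °C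
Reagents that add atoms: none
Why: Borohydride reduction of an aromatic aldehyde is chemoselective and leaves the acetal untouched.

Step 3
Reactants: 3 [3-(methoxymethoxy)phenyl]methanol
Product: 4 1-(bromomethyl)-3-(methoxymethoxy)benzene
Conditions: CBr4, PPh3, CH2Cl2, 0 °C
Reagents that add atoms: carbon tetrabromide, BrC(Br)(Br)Br
Why: Appel bromination converts the benzylic alcohol under neutral conditions that spare the acid-labile MOM group.

Step 4
Reactants: 4 1-(bromomethyl)-3-(methoxymethoxy)benzene
Product: 5 [3-(methoxymethoxy)benzyl]triphenylphosphonium bromide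
Conditions: PPh3, toluene, 110 °C
Reagents that add atoms: triphenylphosphine, c1ccc(cc1)P(c1ccccc1)c1ccccc1
Why: SN2 quaternisation of triphenylphosphine by a benzylic bromide should give the crystalline Wittig salt.

Step 5
Reactants: 6 3,4-dihydroxybenzaldehyde
Product: 7 4-(benzyloxy)-3-hydroxybenzaldehyde
Conditions: BnBr (1.0 equiv), NaHCO3, NaI (cat.), DMF, 40 °C
Reagents that add atoms: benzyl bromide, BrCc1ccccc1
Why: Regioselective Williamson benzylation, because the 4-OH para to the formyl group is the more acidic phenol and is preferentially ionised by hydrogencarbonate, so the 3-OH stays free for the later diaryl ether.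

Step 6
Reactants: 5 [3-(methoxymethoxy)benzyl]triphenylphosphonium bromide; 7 4-(benzyloxy)-3-hydroxybenzaldehyde
Product: 8 2-(benzyloxy)-5-{2-[3-(methoxymethoxy)phenyl]ethenyl}phenol (E/Z mixture)
Conditions: KOtBu (2.2 equiv), THF, 0 °C to rt; aq NH4Cl
Reagents that add atoms: none
Why: Wittig olefination with a semi-stabilised benzyl ylide, the second equivalent of base carrying the phenol through as a phenoxide that is meta to the aldehyde and does not deactivate it; the alkene geometry is irrelevant because both isomers are reduced next.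

Step 7
Reactants: 8 2-(benzyloxy)-5-{2-[3-(methoxymethoxy)phenyl]ethenyl}phenol
Product: 9 2-(benzyloxy)-5-{2-[3-(methoxymethoxy)phenyl]ethyl}phenol
Conditions: TsNHNH2, NaOAc, DME/H2O, reflux
Reagents that add atoms: none
Why: Diimide reduction (diimide generated from tosylhydrazide) saturates the stilbene by concerted syn hydrogen transfer and, unlike Pd/H2, cannot hydrogenolyse the aryl benzyl ether.

Step 8
Reactants: 9 2-(benzyloxy)-5-{2-[3-(methoxymethoxy)phenyl]ethyl}phenol; 10 2-(4-bromophenyl)ethanol
Product: 11 2-{4-[2-(benzyloxy)-5-{2-[3-(methoxymethoxy)phenyl]ethyl}phenoxy]phenyl}ethanol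
Conditions: CuI (cat.), N,N-dimethylglycine·HCl (cat.), Cs2CO3, 1,4-dioxane, 100 °C
Reagents that add atoms: none
Why: Ligand-accelerated Ullmann diaryl ether coupling, in which the electron-rich phenoxide couples with the aryl bromide while the much less acidic primary alcohol of 10 is expected to remain unarylated.

Step 9
Reactants: 11 2-{4-[2-(benzyloxy)-5-{2-[3-(methoxymethoxy)phenyl]ethyl}phenoxy]phenyl}ethanol
Product: 12 1-(benzyloxy)-2-[4-(2-bromoethyl)phenoxy]-4-{2-[3-(methoxymethoxy)phenyl]ethyl}benzene
Conditions: CBr4, PPh3, CH2Cl2, 0 °C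
Reagents that add atoms: carbon tetrabromide, BrC(Br)(Br)Br
Why: Appel bromination of a primary alcohol is neutral and compatible with the MOM, benzyl and diaryl ethers.

Step 10
Reactants: 12 1-(benzyloxy)-2-[4-(2-bromoethyl)phenoxy]-4-{2-[3-(methoxymethoxy)phenyl]ethyl}benzene; 13 dimethyl squarate
Product: 16 3-(2-{4-[2-(benzyloxy)-5-{2-[3-(methoxymethoxy)phenyl]ethyl}phenoxy]phenyl}ethyl)-4-methoxycyclobut-3-ene-1,2-dione, via arylethylmagnesium bromide 14 (not isolated), via bromomagnesium alkoxide of the squarate adduct 15 (not isolated)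
Conditions: Mg, THF, 40 °C; add to 13 (1.5 equiv), THF, −78 °C; TFAA, −78 to 0 °C; aq NaHCO3
Reagents that add atoms: magnesium, [Mg] (present in 14 and 15 only); water, O (carbonyl oxygen at the former methoxy carbon, taken to come from the work-up)
Why: Grignard 1,2-addition to one carbonyl of excess dimethyl squarate, then trifluoroacetylation of the tertiary alkoxide and aqueous work-up, should bring about the usual allylic transposition/hydrolysis of squarate adducts to a 3-alkyl-4-alkoxycyclobutenedione, which attaches the chain to the future C6 of ring D.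

Step 11
Reactants: 16 3-(2-{4-[2-(benzyloxy)-5-{2-[3-(methoxymethoxy)phenyl]ethyl}phenoxy]phenyl}ethyl)-4-methoxycyclobut-3-ene-1,2-dione
Product: 17 3-(2-{4-[2-(benzyloxy)-5-[2-(3-hydroxyphenyl)ethyl]phenoxy]phenyl}ethyl)-4-hydroxycyclobut-3-ene-1,2-dione
Conditions: 3 M aq HCl, THF, 50 °C
Reagents that add atoms: water, O
Why: Aqueous acid hydrolyses the vinylogous methyl ester to the semisquaric acid and cleaves the MOM acetal in the same operation, while the benzyl and diaryl ethers are inert.

Step 12
Reactants: 17 3-(2-{4-[2-(benzyloxy)-5-[2-(3-hydroxyphenyl)ethyl]phenoxy]phenyl}ethyl)-4-hydroxycyclobut-3-ene-1,2-dione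
Product: 19 18-membered macrocyclic 3-aryloxy-4-alkylcyclobut-3-ene-1,2-dione (C4–CH2CH2–ring A para–O–ring B meta–CH2CH2–ring C meta–O–C3; ring-B phenol as benzyl ether), via chlorocyclobutenedione phenol 18 (not isolated)
Conditions: (COCl)2 (1.05 equiv), DMF (cat.), CH2Cl2, 0 °C; evaporate; syringe-pump addition to i-Pr2NEt, CH2Cl2 (1 mM), rt
Reagents that add atoms: oxalyl chloride, ClC(=O)C(=O)Cl (chlorine of intermediate 18 only)
Why: Vilsmeier-type chlorination turns the strongly acidic semisquaric hydroxyl into a vinylogous acid chloride far faster than the un-ionised phenol reacts, and slow addition to base then closes the 18-membered ring by addition–elimination of the ring-C phenoxide at the chlorine-bearing carbon, ring B being blocked as its benzyl ether.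

Step 13
Reactants: 20 methyl vinyl ether
Product: 22 (Z)-1-bromo-2-methoxyethene, via 1,2-dibromo-1-methoxyethane 21 (not isolated)
Conditions: Br2, pentane, −78 °C; concentrate; PhNEt2, 90 °C; distil
Reagents that add atoms: bromine, BrBr
Why: Bromine addition to the enol ether followed by amine-induced dehydrobromination through the α-bromo ether carbon gives the 2-bromovinyl ether, the cis isomer being the favoured one and the one collected on distillation.

Step 14
Reactants: 19 macrocyclic 3-aryloxy-4-alkylcyclobut-3-ene-1,2-dione; 22 (Z)-1-bromo-2-methoxyethene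
Product: 24 macrocyclic 2-alkyl-3-aryloxy-4-hydroxy-4-[(Z)-2-methoxyvinyl]cyclobut-2-en-1-one (racemic at C4; ring-B phenol as benzyl ether), via (Z)-2-methoxyvinyllithium 23 (not isolated)
Conditions: 22, t-BuLi (2 equiv per 22), THF, −78 °C; then 19, −78 °C; aq NH4Cl at −78 °C; base-washed silica
Reagents that add atoms: tert-butyllithium, [Li]C(C)(C)C (lithium of intermediate 23 only)
Why: Bromine–lithium exchange with retention gives the oxygen-coordinated (Z)-vinyllithium, which should add 1,2 at −78 °C to the ketone-like C2 carbonyl next to the aryloxy carbon because the C1 carbonyl is deactivated as a vinylogous aryl ester; the carbinol centre forms as a racemate and is erased in step 15.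

Step 15
Reactants: 24 macrocyclic 2-alkyl-3-aryloxy-4-hydroxy-4-[(Z)-2-methoxyvinyl]cyclobut-2-en-1-one
Product: 26 hydroquinone form of the target with the ring-B phenol as benzyl ether, via macrocyclic dienylketene 25 (not isolated)
Conditions: p-xylene (degassed, 5 mM), 138 °C, Ar
Reagents that add atoms: none
Why: Heating should open the cyclobutenone by a thermally allowed conrotatory 4π electrocyclic cleavage of its C1–C4 bond to dienylketene 25, in which the alkyl- and aryloxy-bearing carbons stay directly bonded, so the 18-membered ring is neither resized nor broken. The ketene carbon then bonds to the methoxy-bearing terminus of the enol ether in a thermal disrotatory 6π electrocyclisation, the only ring closure of the step (six-membered ring D, new bond C1–C2 in quinone numbering), and the cyclohexa-2,4-dienone formed enolises to the hydroquinone. The closest known reaction type is the thermal rearrangement of squarate-derived 4-alkenyl-4-hydroxycyclobutenones to hydroquinones (Moore rearrangement). No stereocentre is created and the racemic carbinol centre of 24 disappears. The one selectivity needed is torquoselectivity: the C4 hydroxyl, as the stronger donor, should rotate outward and so turn the methoxyvinyl group inward toward the ketene, which is the inherent preference of such carbinols; the substitution pattern of ring D was already fixed by the site of addition in step 14.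

Step 16
Reactants: 26 hydroquinone form of the target with the ring-B phenol as benzyl ether
Product: 28 CNP0332646.0 (target quinone), via debenzylated hydroquinone 27 (not isolated)
Conditions: H2 (1 atm), Pd/C, EtOAc, rt; filter under Ar; Ag2O, rt
Reagents that add atoms: none
Why: Hydrogenolysis of the aryl benzyl ether over Pd/C leaves the hydroquinone and diaryl ethers intact, and silver(I) oxide then oxidises only the para-dihydroxyarene to the quinone, the isolated ring-B phenol being expected to be left untouched by this mild oxidant.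

**Compound list**
1 | 3-hydroxybenzaldehyde | O=Cc1cccc(O)c1 | starting material
2 | 3-(methoxymethoxy)benzaldehyde | COCOc1cccc(C=O)c1 | intermediate
3 | [3-(methoxymethoxy)phenyl]methanol | COCOc1cccc(CO)c1 | intermediate
4 | 1-(bromomethyl)-3-(methoxymethoxy)benzene | COCOc1cccc(CBr)c1 | intermediate
5 | [3-(methoxymethoxy)benzyl]triphenylphosphonium bromide | COCOc1cccc(C[P+](c2ccccc2)(c2ccccc2)c2ccccc2)c1.[Br-] | intermediate
6 | 3,4-dihydroxybenzaldehyde | O=Cc1ccc(O)c(O)c1 | starting material
7 | 4-(benzyloxy)-3-hydroxybenzaldehyde | O=Cc1ccc(OCc2ccccc2)c(O)c1 | intermediate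
8 | 2-(benzyloxy)-5-{2-[3-(methoxymethoxy)phenyl]ethenyl}phenol (E/Z mixture) | COCOc1cccc(C=Cc2ccc(OCc3ccccc3)c(O)c2)c1 | intermediate
9 | 2-(benzyloxy)-5-{2-[3-(methoxymethoxy)phenyl]ethyl}phenol | COCOc1cccc(CCc2ccc(OCc3ccccc3)c(O)c2)c1 | intermediate
10 | 2-(4-bromophenyl)ethanol | OCCc1ccc(Br)cc1 | starting material
11 | 2-{4-[2-(benzyloxy)-5-{2-[3-(methoxymethoxy)phenyl]ethyl}phenoxy]phenyl}ethanol | COCOc1cccc(CCc2ccc(OCc3ccccc3)c(Oc3ccc(CCO)cc3)c2)c1 | intermediate
12 | 1-(benzyloxy)-2-[4-(2-bromoethyl)phenoxy]-4-{2-[3-(methoxymethoxy)phenyl]ethyl}benzene | COCOc1cccc(CCc2ccc(OCc3ccccc3)c(Oc3ccc(CCBr)cc3)c2)c1 | intermediate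
13 | dimethyl squarate (3,4-dimethoxycyclobut-3-ene-1,2-dione) | COC1=C(OC)C(=O)C1=O | starting material
14 | Grignard reagent of 12 (2-arylethylmagnesium bromide) | COCOc1cccc(CCc2ccc(OCc3ccccc3)c(Oc3ccc(CC[Mg]Br)cc3)c2)c1 | intermediate (not isolated)
15 | bromomagnesium alkoxide of racemic 4-hydroxy-2,3-dimethoxy-4-(2-arylethyl)cyclobut-2-en-1-one | COC1=C(OC)C(O[Mg]Br)(CCc2ccc(Oc3cc(CCc4cccc(OCOC)c4)ccc3OCc3ccccc3)cc2)C1=O | intermediate (not isolated)
16 | 3-(2-{4-[2-(benzyloxy)-5-{2-[3-(methoxymethoxy)phenyl]ethyl}phenoxy]phenyl}ethyl)-4-methoxycyclobut-3-ene-1,2-dione | COC1=C(CCc2ccc(Oc3cc(CCc4cccc(OCOC)c4)ccc3OCc3ccccc3)cc2)C(=O)C1=O | intermediate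
17 | 3-(2-{4-[2-(benzyloxy)-5-[2-(3-hydroxyphenyl)ethyl]phenoxy]phenyl}ethyl)-4-hydroxycyclobut-3-ene-1,2-dione | OC1=C(CCc2ccc(Oc3cc(CCc4cccc(O)c4)ccc3OCc3ccccc3)cc2)C(=O)C1=O | intermediate
18 | 3-(2-{4-[2-(benzyloxy)-5-[2-(3-hydroxyphenyl)ethyl]phenoxy]phenyl}ethyl)-4-chlorocyclobut-3-ene-1,2-dione | ClC1=C(CCc2ccc(Oc3cc(CCc4cccc(O)c4)ccc3OCc3ccccc3)cc2)C(=O)C1=O | intermediate (not isolated)
19 | 18-membered macrocyclic 3-aryloxy-4-alkylcyclobut-3-ene-1,2-dione, ring-B phenol as benzyl ether | O=C1C(=O)C2=C1CCc1ccc(cc1)Oc1cc(ccc1OCc1ccccc1)CCc1cccc(c1)O2 | intermediate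
20 | methyl vinyl ether | COC=C | starting material
21 | 1,2-dibromo-1-methoxyethane (racemic) | COC(Br)CBr | intermediate (not isolated)
22 | (Z)-1-bromo-2-methoxyethene | CO/C=C\Br | intermediate
23 | (Z)-2-methoxyvinyllithium | CO/C=C\[Li] | intermediate (not isolated)
24 | macrocyclic 2-alkyl-3-aryloxy-4-hydroxy-4-[(Z)-2-methoxyvinyl]cyclobut-2-en-1-one, racemic at C4, ring-B phenol as benzyl ether | O=C1C2=C(Oc3cccc(c3)CCc3ccc(OCc4ccccc4)c(c3)Oc3ccc(CC2)cc3)C1(O)/C=C\OC | intermediate
25 | macrocyclic dienylketene (hydroxyl and aryloxy cis on the central double bond, (Z)-enol ether) | O=C=C1CCc2ccc(cc2)Oc2cc(ccc2OCc2ccccc2)CCc2cccc(c2)O/C1=C(O)/C=C\OC | intermediate (not isolated)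
26 | hydroquinone form of the target, ring-B phenol as benzyl ether | COc1cc(O)c2c(CCc3ccc(cc3)Oc3cc(ccc3OCc3ccccc3)CCc3cccc(c3)O2)c1O | intermediate
27 | hydroquinone form of the target, ring-B phenol free | COc1cc(O)c2c(CCc3ccc(cc3)Oc3cc(ccc3O)CCc3cccc(c3)O2)c1O | intermediate (not isolated)
28 | CNP0332646.0 | COC1=CC(=O)C2=C(CCc3ccc(cc3)Oc3cc(ccc3O)CCc3cccc(c3)O2)C1=O | target

**Totals**
Total step count: 16. Longest linear sequence: 14 steps (steps 1–4, 6–12, 14–16, from 3-hydroxybenzaldehyde).

**Steps most likely to fail**

Step 12. The free ring-C phenol may be acylated by the chlorinating agent, and the chloride may esterify intermolecularly before the dilute ring closure, giving oligomers. The fallback keeps the phenol masked during activation. It sets out from 16: one equivalent of LiOH in THF/H2O at 0 °C cleaves only the vinylogous ester and gives the MOM-protected lithium semisquarate F1. After drying, oxalyl chloride with catalytic DMF in CH2Cl2 converts this salt into the MOM-protected chlorocyclobutenedione F2 with no phenol and no free acid present. Once the volatiles are removed, anhydrous HCl in dioxane at 0 °C cleaves the MOM acetal. The route is rejoined at 18, which is evaporated and cyclised under the high-dilution conditions of step 12.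

Step 14. The vinyllithium may attack the aryloxy-bearing ring carbon (addition–elimination that expels the ring-C phenoxide and reopens the macrocycle) or the deactivated carbonyl, and the reagent may lose its geometry or fragment. The fallback brings in the two carbons as an alkyne and sets the geometry afterwards. It sets out from 22, which with two equivalents of LDA in THF (−78 to 0 °C) is dehydrobrominated and deprotonated to lithium methoxyethynide F3; the hindered diisopropylamine formed should not touch the vinylogous ester at −78 °C. Addition of 19 at −78 °C should give the macrocyclic 4-hydroxy-4-(methoxyethynyl)cyclobutenone F4, an alkynyllithium 1,2-addition of the kind that is most reliable with alkoxycyclobutenediones. F4 is kept cold and semi-hydrogenated with Lindlar catalyst and quinoline (cis addition of hydrogen), and the route is rejoined at 24.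

Step 15. The free tertiary hydroxyl may capture the ketene if rotation brings it inward (butenolide formation), the β-hydroxy enol ether may ionise before the ring opens, or closure within the macrocycle may need temperatures at which 24 decomposes. The fallback caps the hydroxyl first. It sets out from 24, which is silylated (TMSCl, imidazole, DMF) to the trimethylsilyl ether F5; the silyloxy group is still the outward-rotating donor but cannot lactonise or ionise. Thermolysis in p-xylene should then give the mono-silylated hydroquinone F6 (silyloxy group on the carbon between C–H and C–OAr). Degassed K2CO3/MeOH removes the silyl group, and the route is rejoined at 26.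

**Further compounds**
F1 | step 12 | lithium 2-(2-{4-[2-(benzyloxy)-5-{2-[3-(methoxymethoxy)phenyl]ethyl}phenoxy]phenyl}ethyl)-3,4-dioxocyclobut-1-en-1-olate | [Li+].[O-]C1=C(CCc2ccc(Oc3cc(CCc4cccc(OCOC)c4)ccc3OCc3ccccc3)cc2)C(=O)C1=O
F2 | step 12 | 3-(2-{4-[2-(benzyloxy)-5-{2-[3-(methoxymethoxy)phenyl]ethyl}phenoxy]phenyl}ethyl)-4-chlorocyclobut-3-ene-1,2-dione | ClC1=C(CCc2ccc(Oc3cc(CCc4cccc(OCOC)c4)ccc3OCc3ccccc3)cc2)C(=O)C1=O
F3 | step 14 | lithium methoxyethynide | COC#C[Li]
F4 | step 14 | macrocyclic 2-alkyl-3-aryloxy-4-hydroxy-4-(methoxyethynyl)cyclobut-2-en-1-one, racemic at C4, ring-B phenol as benzyl ether | O=C1C2=C(Oc3cccc(c3)CCc3ccc(OCc4ccccc4)c(c3)Oc3ccc(CC2)cc3)C1(O)C#COC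
F5 | step 15 | trimethylsilyl ether of 24 (racemic at C4) | O=C1C2=C(Oc3cccc(c3)CCc3ccc(OCc4ccccc4)c(c3)Oc3ccc(CC2)cc3)C1(O[Si](C)(C)C)/C=C\OC
F6 | step 15 | mono-trimethylsilyl ether of hydroquinone 26 (silyloxy group on the carbon between C–H and C–OAr) | COc1cc(O[Si](C)(C)C)c2c(CCc3ccc(cc3)Oc3cc(ccc3OCc3ccccc3)CCc3cccc(c3)O2)c1O
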